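Within 2.50 h Thursday's product stops rising, and Monday's stops by 4.00 h. The task is to say how the rate in the new flask answers to its spent carrier charge.

common to all: substrate 20 mM

| charge | salt in the second phase | capture agent | spent carrier | remark | volume of the second phase over the first |
|---|---|---|---|---|---|
| Monday's | 50 mM | 6 mM | 0.25 mM | run made earlier |  |
| Thursday's | 50 mM | 6 mM | 0.38 mM | run made earlier |  |
| flask | 50.0 mM | 6.00 mM | 0.50 mM |  | 0.25 |

| run | time / h | product / % |
|---|---|---|
| Monday's | 2.00 | 47.9 |
| Monday's | 4.00 | 48.5 |
| Monday's | 6.00 | 49.3 |
| Monday's | 8.00 | 48.7 |
| Monday's | 10.0 | 49.1 |
| Monday's | 12.0 | 48.6 |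
| Monday's | 15.0 | 49.5 |
| Thursday's | 0.833 | 52.0 |
| Thursday's | 2.50 | 57.5 |
| Thursday's | 4.00 | 57.0 |
| Thursday's | 6.00 | 57.2 |
| Thursday's | 10.0 | 57.3 |
| Thursday's | 12.0 | 56.6 |
| Thursday's | 15.0 | 57.0 |

(readings scatter by 0.5 percentage points)

1. apparent order in spent carrier when 50% of the substrate are converted (percent change of the rate of making product for one percent more spent carrier charged)

- in the second phase: salt in the second phase, spent salt in the second phase; everything else is in the first
- charges count per volume of the first phase; a concentration in a rate is the amount of a species over the volume of its own phase; every rate counts per litre of the first phase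
- steps thought possible: substrate + fresh carrier -> product + spent carrier; spent carrier + salt in the second phase <-> fresh carrier + spent salt in the second phase; spent carrier + capture agent -> trapped intermediate
- the earlier runs hold the two phases in the same ratio of volumes as the flask asked about

I read the tables column against column. From 4.00 h on, Monday averages 9.79 mM of product. From 2.50 h on, Thursday averages 11.4 mM. Thursday stops higher, but its gain is smaller in proportion than its gain in carrier.

I take the stop to mean that the carrier is lost to capture agent, the off-cycle exit, while the exchange with salt stays near balance. Spent salt then grows with product P and pushes back. Let S be substrate and X salt. Let B be the running sum of P dP/(S·X). On this picture, at these charges of substrate, salt and capture agent, B grows in step with carrier lost, whatever the carrier charge.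

The readings give B = 0.0851 for Monday and 0.132 for Thursday. Their ratio is 1.55, and the ratio of the charges is 1.52.

So I carry one quantity: the toll, the carrier lost by the time product reaches 10.0 mM, with the other charges as here. With B there at 0.0902, the two runs give a toll of 0.262 mM.

By my reckoning the new flask keeps 0.238 mM live at that product. I take the rate at fixed conversion to go in step with live carrier, so the order is charge over live carrier, 2.10. The forecast also says 2.1, on the ground that “Rate at fixed conversion is proportional to live carrier”.

The flask gives 2.1.

    substrate + fresh carrier → product + spent carrier (k = 1.40 /M/s)
    spent carrier + salt in the second phase ⇌ fresh carrier + spent salt in the second phase (K = 0.710, k = 9.00 /M/s)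
    spent carrier + capture agent → trapped intermediate (k = 0.450 /M/s)

At that conversion, reached after 0.444 h, the flask makes product at 8.41 mM/h. My toll there is about half of the flask's charge, which by my reckoning leaves 0.238 mM live. Scaled by B to the flask's 62.8% of product at 15.0 h, with B there at 0.178, my toll comes to 0.517 mM against the 0.50 mM charged.

(The runs are calculated on assumed constants; noise was put on by code.)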